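**Strategy.** Ring C is opened at the O1–C8a aryl ether bond, leaving an acyclic, all-anti C2–C3–C4 triol chain between rings A and B. The closure exploits the fact that O1–C8a is a bond to an sp2 carbon of ring A, whereas C2 is an ionisable para-oxybenzylic stereocentre: a palladium-catalysed intramolecular C–O coupling of the free C2 hydroxyl with the C8a chloride forms ring C in one operation without touching any bond at C2, C3 or C4. The precursor carries C2–OH free, C3 as a methoxymethyl ether, C4 as a silylated carbinol (a ketone would suffer retro-aldol loss of C2 and ring B), and methoxymethyl ethers on all phenols.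

Key step: step 12

**Remarks before the steps**

- Assumption: in the magnesium-catalysed aldol (step 4) the N-acylthiazolidinethione is taken to react through its (Z)-enolate on the face remote from the auxiliary benzyl group, so that the (R)-auxiliary gives the (2R,3R) anti adduct; should the glycolate oxygen reverse this sense, the (S)-auxiliary is used and nothing else changes.
- The target is the 2,3-trans (2R,3R) dihydroflavonol. Closure at C8a retains C2, so the chain must be 2,3-anti.
- Descriptors: precursor 21 is (1R,2R,3S) and its cyclisation product 22 is (2R,3R,4S), because the silyloxy-bearing C4 outranks C2 at C3. The same 2,3-trans arrangement reads (2R,3S,4S) in the 4-hydroxy compound 23 and (2R,3R) in ketone 24 and the target.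
- Ring A of the precursor is numbered 6-chloro-2,4-bis(methoxymethoxy)-3-prenylphenyl (prenyl = 3-methylbut-2-en-1-yl).
- Precursor design:
  - O3 is an acetal (MOM), not a silyl or acyl group, since those can migrate to the neighbouring C2 alkoxide under carbonate base and would open the way to a five-membered ring.
  - The halogen at C8a is chlorine because the ortho-chloroaryllithium needed for fragment union survives −78 °C.
  - The C2 hydroxyl is masked temporarily as a triethylsilyl ether, removable beside the C4 tert-butyldimethylsilyl ether.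
  - C4 is taken as the 4S (3,4-anti, Felkin–Anh) epimer, whose silyloxy group becomes pseudo-axial in ring C and avoids the C5 substituent. Any 4R epimer converges at ketone 24.

**Route**

Step 1
Reactants: 1 vanillin
Product: 2 3-methoxy-4-(methoxymethoxy)benzaldehyde
Conditions: MOMCl, i-Pr2NEt, CH2Cl2, 0 °C → rt
Reagents that add atoms: chloromethyl methyl ether, COCCl
Why: Williamson-type O-alkylation of the phenol with the α-chloro ether should give the acetal ether and leave the aldehyde untouched.

Step 2
Reactants: 3 methyl glycolate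
Product: 5 2-(methoxymethoxy)acetic acid, via methyl 2-(methoxymethoxy)acetate 4 (not isolated)
Conditions: MOMCl, i-Pr2NEt, THF, 0 °C → rt; then LiOH, H2O, rt; 1 M HCl to pH 3, 0 °C
Reagents that add atoms: chloromethyl methyl ether, COCCl; lithium hydroxide, [Li+].[OH-]
Why: Acetal ether formation at the hydroxyl followed by ester saponification in the same flask should give the acid, the alkyl MOM ether being stable to hydroxide and to brief cold acidification.

Step 3
Reactants: 5 2-(methoxymethoxy)acetic acid; 6 (R)-4-benzyl-1,3-thiazolidine-2-thione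
Product: 7 (4R)-4-benzyl-3-[(methoxymethoxy)acetyl]-1,3-thiazolidine-2-thione
Conditions: EDC·HCl, DMAP (cat.), CH2Cl2, 0 °C → rt
Reagents that add atoms: none
Why: Carbodiimide-mediated N-acylation (Steglich-type) of the acidic thiazolidinethione N–H is the standard entry to N-acylthiazolidinethiones.

Step 4
Reactants: 7 (4R)-4-benzyl-3-[(methoxymethoxy)acetyl]-1,3-thiazolidine-2-thione; 2 3-methoxy-4-(methoxymethoxy)benzaldehyde
Product: 9 (2R,3R)-1-[(4R)-4-benzyl-2-thioxo-1,3-thiazolidin-3-yl]-3-hydroxy-2-(methoxymethoxy)-3-[3-methoxy-4-(methoxymethoxy)phenyl]propan-1-one, via trimethylsilyl ether of the aldol adduct 8 (not isolated)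
Conditions: MgBr2·OEt2 (20 mol%), Et3N, TMSCl, EtOAc, rt; then 1 M HCl, THF, 0 °C
Reagents that add atoms: none
Why: Magnesium-halide-catalysed direct anti-aldol of a chiral N-acylthiazolidinethione, in which soft enolisation gives the (Z)-enolate that adds to the non-enolisable aromatic aldehyde with anti selectivity on the face remote from the auxiliary benzyl group, so that the auxiliary sets aldol C2 and C3 (later C3 and C2 of the chromane) as R,R while O-silylation by TMSCl turns the catalyst over.

Step 5
Reactants: 9 (2R,3R)-1-[(4R)-4-benzyl-2-thioxo-1,3-thiazolidin-3-yl]-3-hydroxy-2-(methoxymethoxy)-3-[3-methoxy-4-(methoxymethoxy)phenyl]propan-1-one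
Product: 10 (2R,3R)-1-[(4R)-4-benzyl-2-thioxo-1,3-thiazolidin-3-yl]-2-(methoxymethoxy)-3-[3-methoxy-4-(methoxymethoxy)phenyl]-3-(triethylsilyloxy)propan-1-one
Conditions: TESOTf, 2,6-lutidine, CH2Cl2, −78 °C
Reagents that add atoms: triethylsilyl trifluoromethanesulfonate, CC[Si](CC)(CC)OS(=O)(=O)C(F)(F)F
Why: O-silylation of the secondary benzylic alcohol with a silyl triflate and a hindered base is fast at low temperature and should spare the MOM acetals and the thioimide.

Step 6
Reactants: 10 (2R,3R)-1-[(4R)-4-benzyl-2-thioxo-1,3-thiazolidin-3-yl]-2-(methoxymethoxy)-3-[3-methoxy-4-(methoxymethoxy)phenyl]-3-(triethylsilyloxy)propan-1-one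
Product: 11 (2R,3R)-2-(methoxymethoxy)-3-[3-methoxy-4-(methoxymethoxy)phenyl]-3-(triethylsilyloxy)propanal
Conditions: i-Bu2AlH, CH2Cl2, −78 °C; aq. potassium sodium tartrate
Reagents that add atoms: none
Why: Partial reduction of the activated N-acylthiazolidinethione by the aluminium hydride should stop at a hemithioaminal that collapses to the aldehyde on work-up, releasing the auxiliary and leaving the α-stereocentre intact.

Step 7
Reactants: 12 5-chlororesorcinol
Product: 13 1-chloro-3,5-bis(methoxymethoxy)benzene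
Conditions: MOMCl, i-Pr2NEt, CH2Cl2, 0 °C → rt
Reagents that add atoms: chloromethyl methyl ether, COCCl
Why: Double Williamson-type etherification masks both phenols and installs two ortho-directing groups.

Step 8
Reactants: 13 1-chloro-3,5-bis(methoxymethoxy)benzene; 14 prenyl bromide
Product: 17 5-chloro-1,3-bis(methoxymethoxy)-2-(3-methylbut-2-en-1-yl)benzene, via [4-chloro-2,6-bis(methoxymethoxy)phenyl]lithium 15 (not isolated), via [4-chloro-2,6-bis(methoxymethoxy)phenyl]copper 16 (not isolated)
Conditions: s-BuLi, TMEDA, THF, −78 °C; CuI, −78 → −40 °C; prenyl bromide, −40 → 0 °C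
Reagents that add atoms: none
Why: Directed ortho-metalation at the carbon flanked by both MOM ethers, transmetalation to copper and SN2 allylation with prenyl bromide should give the 2-prenyl arene without allylic transposition.

Step 9
Reactants: 17 5-chloro-1,3-bis(methoxymethoxy)-2-(3-methylbut-2-en-1-yl)benzene; 11 (2R,3R)-2-(methoxymethoxy)-3-[3-methoxy-4-(methoxymethoxy)phenyl]-3-(triethylsilyloxy)propanal
Product: 19 (1S,2S,3R)-1-[6-chloro-2,4-bis(methoxymethoxy)-3-(3-methylbut-2-en-1-yl)phenyl]-2-(methoxymethoxy)-3-[3-methoxy-4-(methoxymethoxy)phenyl]-3-(triethylsilyloxy)propan-1-ol, via [6-chloro-2,4-bis(methoxymethoxy)-3-(3-methylbut-2-en-1-yl)phenyl]lithium 18 (not isolated)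
Conditions: n-BuLi, TMEDA, THF, −78 °C; then 11, THF, −78 °C; sat. aq. NH4Cl at −78 °C
Reagents that add atoms: none
Why: A second directed ortho-lithiation, at the ring position flanked by a MOM ether and chlorine, gives an ortho-chloroaryllithium that is stable to LiCl loss at −78 °C and undergoes 1,2-addition to the aldehyde, the new carbinol centre (later C4) being expected mainly in the Felkin–Anh (3,4-anti, S) sense and being removed again at the ketone stage, while the cold quench forestalls O-to-O silyl migration.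

Step 10
Reactants: 19 (1S,2S,3R)-1-[6-chloro-2,4-bis(methoxymethoxy)-3-(3-methylbut-2-en-1-yl)phenyl]-2-(methoxymethoxy)-3-[3-methoxy-4-(methoxymethoxy)phenyl]-3-(triethylsilyloxy)propan-1-ol
Product: 20 tert-butyl{[(1S,2R,3R)-1-[6-chloro-2,4-bis(methoxymethoxy)-3-(3-methylbut-2-en-1-yl)phenyl]-2-(methoxymethoxy)-3-[3-methoxy-4-(methoxymethoxy)phenyl]-3-(triethylsilyloxy)propyl]oxy}dimethylsilane
Conditions: TBSOTf, 2,6-lutidine, CH2Cl2, −78 → 0 °C
Reagents that add atoms: tert-butyldimethylsilyl trifluoromethanesulfonate, CC(C)(C)[Si](C)(C)OS(=O)(=O)C(F)(F)F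
Why: O-silylation of the hindered benzylic alcohol with the silyl triflate under basic conditions is reliable and avoids ionisation at the electron-rich benzylic C4.

Step 11
Reactants: 20 tert-butyl{[(1S,2R,3R)-1-[6-chloro-2,4-bis(methoxymethoxy)-3-(3-methylbut-2-en-1-yl)phenyl]-2-(methoxymethoxy)-3-[3-methoxy-4-(methoxymethoxy)phenyl]-3-(triethylsilyloxy)propyl]oxy}dimethylsilane
Product: 21 (1R,2R,3S)-3-[tert-butyl(dimethyl)silyloxy]-3-[6-chloro-2,4-bis(methoxymethoxy)-3-(3-methylbut-2-en-1-yl)phenyl]-2-(methoxymethoxy)-1-[3-methoxy-4-(methoxymethoxy)phenyl]propan-1-ol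
Conditions: HF·pyridine, pyridine, THF, 0 °C
Reagents that add atoms: none
Why: Selective desilylation, since buffered HF·pyridine cleaves a triethylsilyl ether far faster than a hindered tert-butyldimethylsilyl ether and leaves MOM acetals alone.

Step 12
Reactants: 21 (1R,2R,3S)-3-[tert-butyl(dimethyl)silyloxy]-3-[6-chloro-2,4-bis(methoxymethoxy)-3-(3-methylbut-2-en-1-yl)phenyl]-2-(methoxymethoxy)-1-[3-methoxy-4-(methoxymethoxy)phenyl]propan-1-ol
Product: 22 (2R,3R,4S)-4-[tert-butyl(dimethyl)silyloxy]-3,5,7-tris(methoxymethoxy)-2-[3-methoxy-4-(methoxymethoxy)phenyl]-6-(3-methylbut-2-en-1-yl)chromane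
Conditions: Pd(OAc)2 (5 mol%), rac-2-(di-tert-butylphosphino)-1,1'-binaphthyl (6 mol%), Cs2CO3, toluene, 80 °C
Reagents that add atoms: none
Why: Zerovalent palladium, formed in the flask from Pd(OAc)2 and the bulky di-tert-butylbiarylphosphine, inserts into the C8a–Cl bond of ring A, Cs2CO3 exchanges chloride on the metal for the C2 alkoxide, and C–O reductive elimination releases the chromane. This is the Buchwald–Hartwig-type palladium-catalysed intramolecular etherification of aryl halides with secondary alcohols. Ring C is closed by reductive elimination from a seven-membered palladacycle, the only new bond being O1–C8a, with the oxygen tethered through C2–C3–C4–C4a reaching the arene carbon in a six-membered mode. No stereocentre is created, and C2, C3 and C4 keep their configurations because only the O–H and C(sp2)–Cl bonds are broken. The step needs reductive elimination to outrun β-hydride elimination at the C2–H of the palladium-bound benzylic alkoxide, which the bulky, electron-rich monophosphine favours, and it needs the C2 oxygen to be the only competent nucleophile, which the substrate secures because O3 is a non-migrating acetal and O4 is silylated and could in any case give only a four-membered ring.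

Step 13
Reactants: 22 (2R,3R,4S)-4-[tert-butyl(dimethyl)silyloxy]-3,5,7-tris(methoxymethoxy)-2-[3-methoxy-4-(methoxymethoxy)phenyl]-6-(3-methylbut-2-en-1-yl)chromane
Product: 23 (2R,3S,4S)-3,5,7-tris(methoxymethoxy)-2-[3-methoxy-4-(methoxymethoxy)phenyl]-6-(3-methylbut-2-en-1-yl)chroman-4-ol
Conditions: Bu4NF, THF, 0 °C → rt
Reagents that add atoms: none
Why: Fluoride-mediated desilylation should free the C4 hydroxyl while the MOM acetals and the aryl ether are inert to fluoride.

Step 14
Reactants: 23 (2R,3S,4S)-3,5,7-tris(methoxymethoxy)-2-[3-methoxy-4-(methoxymethoxy)phenyl]-6-(3-methylbut-2-en-1-yl)chroman-4-ol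
Product: 24 (2R,3R)-3,5,7-tris(methoxymethoxy)-2-[3-methoxy-4-(methoxymethoxy)phenyl]-6-(3-methylbut-2-en-1-yl)chroman-4-one
Conditions: Dess–Martin periodinane, NaHCO3, CH2Cl2, 0 °C → rt
Reagents that add atoms: none
Why: Dess–Martin oxidation converts the secondary benzylic alcohol into the aryl ketone under buffered, non-epimerising conditions that tolerate the prenyl group and the acetals.

Step 15
Reactants: 24 (2R,3R)-3,5,7-tris(methoxymethoxy)-2-[3-methoxy-4-(methoxymethoxy)phenyl]-6-(3-methylbut-2-en-1-yl)chroman-4-one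
Product: 25 (2R,3R)-3,5,7-trihydroxy-2-(4-hydroxy-3-methoxyphenyl)-6-(3-methylbut-2-en-1-yl)chroman-4-one
Conditions: 3 M aq. HCl, MeOH, 50 °C
Reagents that add atoms: none
Why: Acid-catalysed acetal methanolysis should remove the three aryl MOM ethers and the C3 MOM ether under conditions commonly used for prenylated flavanones, the 2,3-trans arrangement being the thermodynamically preferred one.

**Compound list**

1 | vanillin (4-hydroxy-3-methoxybenzaldehyde) | COc1cc(C=O)ccc1O | starting material
2 | 3-methoxy-4-(methoxymethoxy)benzaldehyde | COCOc1ccc(C=O)cc1OC | intermediate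
3 | methyl glycolate | COC(=O)CO | starting material
4 | methyl 2-(methoxymethoxy)acetate | COCOCC(=O)OC | intermediate (not isolated)
5 | 2-(methoxymethoxy)acetic acid | COCOCC(=O)O | intermediate
6 | (R)-4-benzyl-1,3-thiazolidine-2-thione | S=C1N[C@H](Cc2ccccc2)CS1 | starting material
7 | (4R)-4-benzyl-3-[(methoxymethoxy)acetyl]-1,3-thiazolidine-2-thione | COCOCC(=O)N1C(=S)SC[C@H]1Cc1ccccc1 | intermediate
8 | (2R,3R)-1-[(4R)-4-benzyl-2-thioxo-1,3-thiazolidin-3-yl]-2-(methoxymethoxy)-3-[3-methoxy-4-(methoxymethoxy)phenyl]-3-(trimethylsilyloxy)propan-1-one | COc1cc([C@@H](O[Si](C)(C)C)[C@@H](OCOC)C(=O)N2C(=S)SC[C@H]2Cc3ccccc3)ccc1OCOC | intermediate (not isolated)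
9 | (2R,3R)-1-[(4R)-4-benzyl-2-thioxo-1,3-thiazolidin-3-yl]-3-hydroxy-2-(methoxymethoxy)-3-[3-methoxy-4-(methoxymethoxy)phenyl]propan-1-one | COc1cc([C@@H](O)[C@@H](OCOC)C(=O)N2C(=S)SC[C@H]2Cc3ccccc3)ccc1OCOC | intermediate
10 | (2R,3R)-1-[(4R)-4-benzyl-2-thioxo-1,3-thiazolidin-3-yl]-2-(methoxymethoxy)-3-[3-methoxy-4-(methoxymethoxy)phenyl]-3-(triethylsilyloxy)propan-1-one | COc1cc([C@@H](O[Si](CC)(CC)CC)[C@@H](OCOC)C(=O)N2C(=S)SC[C@H]2Cc3ccccc3)ccc1OCOC | intermediate
11 | (2R,3R)-2-(methoxymethoxy)-3-[3-methoxy-4-(methoxymethoxy)phenyl]-3-(triethylsilyloxy)propanal | COc1cc([C@@H](O[Si](CC)(CC)CC)[C@@H](OCOC)C=O)ccc1OCOC | intermediate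
12 | 5-chlororesorcinol | Oc1cc(O)cc(Cl)c1 | starting material
13 | 1-chloro-3,5-bis(methoxymethoxy)benzene | COCOc1cc(Cl)cc(OCOC)c1 | intermediate
14 | prenyl bromide (1-bromo-3-methylbut-2-ene) | CC(C)=CCBr | starting material
15 | [4-chloro-2,6-bis(methoxymethoxy)phenyl]lithium | [Li]c1c(OCOC)cc(Cl)cc1OCOC | intermediate (not isolated)
16 | [4-chloro-2,6-bis(methoxymethoxy)phenyl]copper | [Cu]c1c(OCOC)cc(Cl)cc1OCOC | intermediate (not isolated)
17 | 5-chloro-1,3-bis(methoxymethoxy)-2-(3-methylbut-2-en-1-yl)benzene | COCOc1cc(Cl)cc(OCOC)c1CC=C(C)C | intermediate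
18 | [6-chloro-2,4-bis(methoxymethoxy)-3-(3-methylbut-2-en-1-yl)phenyl]lithium | [Li]c1c(Cl)cc(OCOC)c(CC=C(C)C)c1OCOC | intermediate (not isolated)
19 | (1S,2S,3R)-1-[6-chloro-2,4-bis(methoxymethoxy)-3-(3-methylbut-2-en-1-yl)phenyl]-2-(methoxymethoxy)-3-[3-methoxy-4-(methoxymethoxy)phenyl]-3-(triethylsilyloxy)propan-1-ol | COc1cc([C@@H](O[Si](CC)(CC)CC)[C@@H](OCOC)[C@@H](O)c2c(Cl)cc(OCOC)c(CC=C(C)C)c2OCOC)ccc1OCOC | intermediate
20 | tert-butyl{[(1S,2R,3R)-1-[6-chloro-2,4-bis(methoxymethoxy)-3-(3-methylbut-2-en-1-yl)phenyl]-2-(methoxymethoxy)-3-[3-methoxy-4-(methoxymethoxy)phenyl]-3-(triethylsilyloxy)propyl]oxy}dimethylsilane | COc1cc([C@@H](O[Si](CC)(CC)CC)[C@@H](OCOC)[C@@H](O[Si](C)(C)C(C)(C)C)c2c(Cl)cc(OCOC)c(CC=C(C)C)c2OCOC)ccc1OCOC | intermediate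
21 | (1R,2R,3S)-3-[tert-butyl(dimethyl)silyloxy]-3-[6-chloro-2,4-bis(methoxymethoxy)-3-(3-methylbut-2-en-1-yl)phenyl]-2-(methoxymethoxy)-1-[3-methoxy-4-(methoxymethoxy)phenyl]propan-1-ol | COc1cc([C@@H](O)[C@@H](OCOC)[C@@H](O[Si](C)(C)C(C)(C)C)c2c(Cl)cc(OCOC)c(CC=C(C)C)c2OCOC)ccc1OCOC | intermediate
22 | (2R,3R,4S)-4-[tert-butyl(dimethyl)silyloxy]-3,5,7-tris(methoxymethoxy)-2-[3-methoxy-4-(methoxymethoxy)phenyl]-6-(3-methylbut-2-en-1-yl)chromane | COc1cc([C@H]2Oc3cc(OCOC)c(CC=C(C)C)c(OCOC)c3[C@H](O[Si](C)(C)C(C)(C)C)[C@@H]2OCOC)ccc1OCOC | intermediate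
23 | (2R,3S,4S)-3,5,7-tris(methoxymethoxy)-2-[3-methoxy-4-(methoxymethoxy)phenyl]-6-(3-methylbut-2-en-1-yl)chroman-4-ol | COc1cc([C@H]2Oc3cc(OCOC)c(CC=C(C)C)c(OCOC)c3[C@H](O)[C@@H]2OCOC)ccc1OCOC | intermediate
24 | (2R,3R)-3,5,7-tris(methoxymethoxy)-2-[3-methoxy-4-(methoxymethoxy)phenyl]-6-(3-methylbut-2-en-1-yl)chroman-4-one | COc1cc([C@H]2Oc3cc(OCOC)c(CC=C(C)C)c(OCOC)c3C(=O)[C@@H]2OCOC)ccc1OCOC | intermediate
25 | (2R,3R)-3,5,7-trihydroxy-2-(4-hydroxy-3-methoxyphenyl)-6-(3-methylbut-2-en-1-yl)chroman-4-one | COc1cc([C@H]2Oc3cc(O)c(CC=C(C)C)c(O)c3C(=O)[C@@H]2O)ccc1O | target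

**Step count and risks**

Total step count: 15.
Longest linear sequence: 12 steps (methyl glycolate 3 to target 25 through steps 2–6 and 9–15); 11 steps from vanillin.

Steps most likely to fail:

1. Step 12. β-Hydride elimination from the palladium-bound benzylic C2 alkoxide (oxidation at C2 with hydrodechlorination of ring A) or slow oxidative addition into the hindered C8a–Cl bond may outpace C–O reductive elimination. Fallback, an aryne etherification without a transition metal: from precursor 21, LiTMP (3 equiv, THF, −78 → 0 °C) would deprotonate the C2 hydroxyl and the ring hydrogen between chlorine and the C7 MOM ether and expel LiCl, giving the C8–C8a aryne alkoxide F1. The tethered C2 alkoxide should capture it at C8a, the site favoured by both the tether and the inductive effect of the C7 oxygen. Protonation of the C8 carbanion on work-up comes back to chromane 22, again without breaking a bond at C2.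

2. Step 9. Deprotonation may occur at the benzylic–allylic prenyl methylene instead of the ring, the ortho-chloroaryllithium may lose LiCl to an aryne on any warming, or the hindered basic aryllithium may enolise the α-alkoxy aldehyde. Fallback, a magnesium carbanion made by an amide base: from arene 17, directed magnesiation with TMPMgCl·LiCl (THF, 0 °C → rt) would give the arylmagnesium chloride F2, which does not eliminate to an aryne at these temperatures and is far less basic. Its addition to aldehyde 11 (THF, −20 °C) comes back to carbinol 19; a different C4 epimer ratio is immaterial.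

3. Step 4. The α-alkoxy group may bind magnesium and erode anti or facial selectivity, catalyst turnover may stall, or MOM groups may be lost to silyl bromide formed from the catalyst. Fallback, a catalyst-controlled Mukaiyama aldol instead of an auxiliary-controlled enolate aldol: from acid 5, thioesterification (EtSH, EDC·HCl, DMAP) would give S-ethyl 2-(methoxymethoxy)ethanethioate F3, and LDA/TMSCl (THF, −78 °C) its (Z)-ketene silyl acetal F4. Addition of F4 to aldehyde 2 under Sn(OTf)2, a proline-derived chiral diamine (the enantiomer that gives the 2R,3R adduct) and Bu2Sn(OAc)2 in CH2Cl2 at −78 °C should give the anti hydroxy thioester F5. Silylation (TESOTf, 2,6-lutidine) would give the triethylsilyl ether F6, and i-Bu2AlH (CH2Cl2, −78 °C) would reduce the thioester to aldehyde 11, where the route is rejoined.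

**Further compounds**

F1 | step 12 | lithium (1R,2R,3S)-3-[tert-butyl(dimethyl)silyloxy]-3-[5,6-didehydro-2,4-bis(methoxymethoxy)-3-(3-methylbut-2-en-1-yl)phenyl]-2-(methoxymethoxy)-1-[3-methoxy-4-(methoxymethoxy)phenyl]propan-1-olate (aryne, not isolated) | COc1cc([C@@H](O[Li])[C@@H](OCOC)[C@@H](O[Si](C)(C)C(C)(C)C)C2=C(OCOC)C(CC=C(C)C)=C(OCOC)C#C2)ccc1OCOC
F2 | step 9 | chloro[6-chloro-2,4-bis(methoxymethoxy)-3-(3-methylbut-2-en-1-yl)phenyl]magnesium (LiCl complex, not isolated) | Cl[Mg]c1c(Cl)cc(OCOC)c(CC=C(C)C)c1OCOC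
F3 | step 4 | S-ethyl 2-(methoxymethoxy)ethanethioate | CCSC(=O)COCOC
F4 | step 4 | (Z)-1-(ethylsulfanyl)-2-(methoxymethoxy)-1-(trimethylsilyloxy)ethene | CCS/C(O[Si](C)(C)C)=C\OCOC
F5 | step 4 | S-ethyl (2R,3R)-3-hydroxy-2-(methoxymethoxy)-3-[3-methoxy-4-(methoxymethoxy)phenyl]propanethioate | COc1cc([C@@H](O)[C@@H](OCOC)C(=O)SCC)ccc1OCOC
F6 | step 4 | S-ethyl (2R,3R)-2-(methoxymethoxy)-3-[3-methoxy-4-(methoxymethoxy)phenyl]-3-(triethylsilyloxy)propanethioate | COc1cc([C@@H](O[Si](CC)(CC)CC)[C@@H](OCOC)C(=O)SCC)ccc1OCOC
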